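Birch starts slowly and then hurries: it loses 0.00940 M of Xa in its first 1.9 min, and 0.0660 M in its last interval of that length. Xa turns into Xp with a little Xc as catalyst.

| flask | Xa | Xc | time |
|---|---|---|---|
| birch | 0.400 M | 8.00 × 10⁻⁴ M |  |
| oak | 0.400 M | 0.00120 M |  |
| ash | 0.200 M | 8.00 × 10⁻⁴ M |  |
| cedar | 0.800 M | 0.00240 M | 9.5 min |

| run | time / min | [Xa] / M |
|---|---|---|
| birch run | 1.9 | 0.3906 |
| birch run | 3.8 | 0.3743 |
| birch run | 5.7 | 0.3401 |
| birch run | 7.6 | 0.2960 |
| birch run | 9.5 | 0.2300 |
| oak run | 1.9 | 0.3892 |
| oak run | 3.8 | 0.3713 |
| oak run | 5.7 | 0.3340 |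
| oak run | 7.6 | 0.2808 |
| oak run | 9.5 | 0.2090 |
| ash run | 1.9 | 0.1939 |
| ash run | 3.8 | 0.1878 |
| ash run | 5.7 | 0.1789 |
| ash run | 7.6 | 0.1714 |
| ash run | 9.5 | 0.1578 |

(readings scatter by 0.002 M)

- the exponent of [Xa] in the starting rate at the charge of the birch run (at the point where two percent of the Xa have become Xp) (one fixed amount of Xp, the same in the runs compared)
- the exponent of [Xc] in the starting rate at the charge of the birch run (at the point where two percent of the Xa have become Xp)
- Xa in the cedar run at 9.5 min, as a share of the Xa charged

- Overall: Xa -> Xp, with Xc as catalyst.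
- Constant volume, constant temperature.
- The analysis sees a species whether free or bound.
- An order is taken over about fifteen percent of the charge, up and down.

Two chemists dispute cedar. The first holds that Xc does the work, giving each Xa a steady chance per minute in step with Xc. She points to oak, which has more Xc and stands lower than birch at 9.5 min, 0.2090 M against 0.2300 M. She takes the chance from the first birch reading, multiplies it by 3.00 for cedar's Xc, and keeps 70.0 % of cedar's Xa at 9.5 min.

The second holds that Xp makes more Xp (autocatalysis). Since Xa and Xp together make up the charge, he watches the ratio of Xp to Xa, and his measure is the odds time τ, the time in which that ratio grows by a factor e. The last two birch readings give τ = 2.55 min. The last two oak readings give 2.48 min, although oak has 1.50 times birch's Xc. On his view τ goes inversely with the Xa charged, so cedar's is 1.28 min. The ratio also goes up 3 times between a quarter and half of the charge turned, which takes ln(3)·τ.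

The forecast takes his side, on the ground that “the product speeds the reaction”. It gives orders of 0.85 in Xa and 0.35 in Xc, and 10 % of cedar's Xa left, within 4 % to 22 %. My own reckoning differs: if cedar's ratio sets out from where birch's line points back to, 3.18 % is left, less than the forecast says.

The simulation gives orders of 0.89 and 0.22, and 5.68 % of cedar's Xa left.

    Xc + Xa ⇌ Xc.Xa (94.80 M⁻¹ min⁻¹, 24.72 min⁻¹)
    Xc.Xa → Xp + Xc (2.934 min⁻¹)
    Xa + Xp → 2 Xp (0.8940 M⁻¹ min⁻¹)
    Xa → Xp (0.005196 min⁻¹)

Cedar's 9.5 min holds 7.42 of the odds times reckoned for it, and its Xa falls to 5.68 % because of the step Xa + Xp → 2 Xp; the same flask run without that step keeps 89.3 %. The steady view comes nearer in birch's charge run without that step, where the order in Xc is 0.40 instead of 0.22, though still short of the 1 it claims. Ash, charged with half of birch's Xa, gets by his rule an odds time of 5.11 min, which gives 5.61 min from quarter to half, and the simulation's time for that stretch in ash is 5.27 min.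

The runs are calculated from invented constants, and the scatter is random.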